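The constants used here come from no measurement.

Links do not keep.

| setting | dusk | dawn | midnight | spring |
|---|---|---|---|---|
| solid first end groups | 0.0010 M | 0.0010 M | 0.0010 M | 0.0010 M |
| second end groups | 0.980 mM | 0.980 mM | 0.980 mM (fed, over 12 s) | 0.980 mM |
| third end groups | 1.00 mM (fed, over 12 s) | 1.00 mM | 1.00 mM | 1.00 mM (in portions, 5, over 12 s) |
| temperature | 100 °C | 100 °C |  | 100 °C |
| time | 15 s | 15 s | 15 s | 15 s |
| remark | all else is in the flask from the start; the feed brings no volume worth counting | everything together at the start | the addition at 70 °C, then warmed to 100 °C; the feed brings no volume worth counting | first portion at the start, last at 12 s |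

1. the best flask by share of links in links plus over-reaction product; "all alike" if 1.5 percentage points covers them all (dusk / dawn / midnight / spring / all alike)
2. share of links in links plus over-reaction product at the end, dusk
3. share of links in links plus over-reaction product at the end, dawn
4. share of links in links plus over-reaction product at the end, midnight
5. share of links in links plus over-reaction product at the end, spring

- a step written with two of one species runs at k times the square of its concentration and takes two of it each time
- solid, in amounts per volume of the solution: solid first end groups
- constants are those at 100 °C; use the activation energies for any other temperature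
- at the start none of the solid first end groups is in solution

    first end groups + second end groups → links (k1 = 9940 M⁻¹ s⁻¹, Ea1 = 28.0 kJ mol⁻¹)
    second end groups + third end groups → links of the second sort (k2 = 9950 M⁻¹ s⁻¹, Ea2 = 46.0 kJ mol⁻¹)
    solid first end groups ⇌ first end groups, rate k3*(cs3 - [first end groups]) while solid is left; crystals form when [first end groups] > cs3 (cs3 = 0.12 mM, k3 = 0.206 s⁻¹)
    2 third end groups → homo dimer (k4 = 183 M⁻¹ s⁻¹, Ea4 = 51.0 kJ mol⁻¹)
    links → over-reaction product (k5 = 0.0842 s⁻¹, Ea5 = 104 kJ mol⁻¹)
    (constants at 100 °C)

I reckoned with the link life τ, the mean time a link lasts at 100 °C before it turns into over-reaction product, τ = 11.9 s. A link that waits a time w at 100 °C is still a link with chance exp(−w/τ), so in a flask at that temperature the share asked for is roughly that chance at the typical wait.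

In dawn, second end groups and third end groups start nearly equal, so second end groups fall roughly as the inverse of 9950 M⁻¹ s⁻¹ times the time. At the start of dawn they catch dissolved first end groups at 9.74 s⁻¹, faster than the solid's coefficient 0.206 s⁻¹, so at that stage dissolving is the rate-limiting step. In dawn, control changes hands when the two match, at 4.85 s. Taking dawn's links as made evenly up to then, the typical link is made at 2.42 s, which gives a share of 34.7%.

For midnight I took the cold feed as holding links still, because the step that spoils them has the highest activation energy. The wait in midnight then starts at 12 s, which gives 77.7%. I made no number for dusk or spring.

The forecast named midnight, with 42.1% for dusk, 32.7% for dawn, 79% for midnight and 42% for spring, on the ground that “The share depends only on when links form”. Its dawn figure stood lower than mine.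

The flasks gave 43.8% in dusk, 34.7% in dawn, 78.8% in midnight and 45.2% in spring, so midnight was best. Midnight's over-reaction product stood at 0.305% of the solid charged at 12.0 s and at 4.60% at 15.0 s.

In dawn, the step of second end groups with third end groups had 99.2% of its turnover up to 15 s behind it at 3.00 s, while the link-making step had 70% of its own by then and half by 1.97 s. Dawn's second end groups stood at 0% at 15.0 s, and links went on turning into over-reaction product, so carrying 34.7% forward 10.0 s with τ gave 15.0%, and dawn read at 25 s stood at 15.0%.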